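## Structural features

The target is an achiral tridepside built from three 6-methyl-2,4-dioxygenated benzoyl units: ring A (the dihydroxy end), ring B (the middle) and ring C (the methoxy acid). In each ring C1 carries the carbonyl carbon, C2 and C4 carry oxygen and C6 carries a methyl group. The C1 carbonyl of ring A is esterified to O4 of ring B, and the C1 carbonyl of ring B to O4 of ring C. Ring C ends in a free carboxylic acid and is the only ring whose O2 is methylated. There is no stereocentre and no ring beyond the three benzene rings, so the problem is one of connectivity and oxygen differentiation. Both ester carbonyls lie between an ortho oxygen and an ortho methyl group, which slows acyl substitution while the esters are being made. The finished depside esters, each with a free ortho hydroxyl, are open to solvolysis and acyl transfer in base or hot alcohols, the electron-rich acids decarboxylate readily, and the O2 methyl ether of ring C must outlast every deprotection. The real difficulty is to tell five oxygen functions apart (three phenols, one methyl ether, one acid) and to forge two hindered aryl esters without scrambling, ending with a deprotection that needs neither acid nor base. The key step uses a feature of ring C: C4 is meta to both C2 (methoxy) and C6 (methyl), so C4–H is the only aromatic C–H of a 2-methoxy-6-methylbenzoate with hydrogen on both neighbours (C3 and C5). Sterically ruled borylation can therefore put boron on C4, and a copper-mediated oxidative coupling can turn the C4–B bond into the C4–O bond of the B–C ester.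

## Logic of the disconnections

**14 ⇒ 13.** Four benzylic C–O bonds are cut at once: the three O–CH2 bonds of the benzyl ethers on rings A and B and the O–CH2 bond of the ring C ester. Hydrogenolysis is neutral, so neither depside ester nor the methyl ether is endangered, and one operation reaches the target. The demand is that every protecting group in 13 be benzylic. A tert-butyl ester on ring C was set aside for two reasons. It would need a second, acidic deprotection. It would also have to survive hours at 60 °C beside a Lewis-acidic copper salt that releases strong acid when the carboxylate binds, and its early loss would unmask a second carboxylic acid able to couple in its turn. A plain benzyl ester would bring three unhindered arene C–H bonds into the borylation. The 3,5-dimethylbenzyl ester meets all three needs: each of its aromatic C–H bonds lies between two substituents, it has the acid stability of a benzyl ester, and hydrogen cleaves it like one.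

**13 ⇒ 7 + 12.** The aryl C4–O bond of the B–C ester is cut, not the acyl C–O bond. This splits the molecule into an A–B acid and a ring C arylboron partner of comparable size, and the doubly ortho-substituted carbonyl of ring B is never asked to accept a nucleophile. The forward step requires that 7 hold no free phenol (it would be arylated as well), that 12 carry boron at C4 only, and that O-arylation outrun protodeboronation and hydroxylation of the C–B bond.

**12 ⇒ 9 + 10 (through 11), and 9 ⇒ 8.** The C4–B bond is traced back to C4–H. Steric control by the catalyst selects the one C–H with two hydrogen neighbours, so no halogen or directing group is needed. The pinacol ester 11 is unmasked in the same flask because the free boronic acid transfers its aryl group to copper more readily. The ester O–CH2 bond of 9 is cut to 8; carboxylate alkylation is indifferent to the hindrance at the acyl carbon.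

**7 ⇒ 6 ⇒ 5.** The carboxyl of ring B is traced back to a formyl group, and the O2–CH2 bond of the ring B benzyl ether is cut. A formyl group is a carboxyl surrogate that needs no ester cleavage next to the depside ester, and its hydrogen bond to O2–H differentiates the two phenols of ring B without a protecting group. The oxidation must not chlorinate the electron-rich rings, and the benzylation must not cleave the aryl ester.

**5 ⇒ 3 + 1 (through 4).** The acyl C–O bond of the A–B ester is cut. Here the phenol partner is a simple starting material that can be used freely, so classical acyl transfer through a mixed anhydride is acceptable. The step must acylate O4 and leave the hydrogen-bonded O2–H alone.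

**3 ⇒ 2 ⇒ 1.** The same oxidation and benzylation are applied in reverse order of difficulty, so both halves of the A–B unit come from the single starting material 1.

## Other disconnections considered

**Alternative 1:** The cut removes four bonds of ring B (C1–C6, C1–C2, C3–C4, C4–C5), so that ring B is grown on the ester oxygen of ring C.

- **Forward key step.** Irradiation of the diazo keto ester A1 (benzyl 4-[(2-diazo-4-methyl-3-oxopent-4-enoyl)oxy]-2-methoxy-6-methylbenzoate) should trigger a Wolff rearrangement with migration of the isopropenyl group (C1–C6). The vinylketene should add the siloxyalkyne A2 ((ethynyloxy)triisopropylsilane) in a [2+2] sense (C3–C4, C1–C2). Four-electron opening of the cyclobutenone, six-electron closure (C4–C5) and tautomerisation would give A3 (benzyl 4-({4-hydroxy-6-methyl-2-[(triisopropylsilyl)oxy]benzoyl}oxy)-2-methoxy-6-methylbenzoate).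
- **In its favour.** Ring B is created with its hindered ester to ring C already in place, O2 silylated and O4 free. The chosen route pays for that differentiation with a hydrogen-bond-controlled acylation and a separate benzylation, so on this point the alternative is the better plan. The polarity of A2 sets the regiochemistry without a directing group.
- **Against it here.** A1 needs a ring C phenol whose O4 is already distinguished from O2, which is the problem boron solves in the chosen plan, followed by a β-keto ester acylation and a diazo transfer. Wolff rearrangement of a 2-diazo-1,3-dicarbonyl compound competes with other carbene pathways and with aryloxy migration, and the ester-substituted vinylketene is a strong electrophile that may dimerise. A2 is a sensitive reagent that must be prepared. After A3 there remain acylation of O4 with 3, a fluoride desilylation beside two depside esters (a risk of acyl transfer) and a hydrogenolysis.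
- **Comparison.** On structure it handles ring B well and leaves the oxygen pattern of ring C unsolved. On mechanism it depends on a photochemical cascade of four pericyclic events where the chosen plan needs one ipso substitution at copper. On step economy it is expected to be several operations longer and less convergent, since the rings are joined one after another.

**Alternative 2:** The cut removes the C2–O bonds of rings A and B, so both ortho hydroxyls are introduced last.

- **Forward key step.** A4 (benzyl 4-[(4-{[4-(benzyloxy)-2-methylbenzoyl]oxy}-2-methylbenzoyl)oxy]-2-methoxy-6-methylbenzoate), the tridepside lacking both oxygens, would be treated with [RuCl2(p-cymene)]2 and PhI(OCOCF3)2 in CF3CO2H/(CF3CO)2O. Each aryl ester carbonyl should guide divalent ruthenium to the single free ortho C–H of its own ring. Oxidation and C–O reductive elimination should give aryl trifluoroacetates and, after work-up, A5 (benzyl 4-[(4-{[4-(benzyloxy)-2-hydroxy-6-methylbenzoyl]oxy}-2-hydroxy-6-methylbenzoyl)oxy]-2-methoxy-6-methylbenzoate).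
- **In its favour.** On step economy it is the better plan on paper. The ortho oxygens never need protection, the esterifications that assemble A4 involve acyl carbons with one ortho substituent only and are easier than those of the chosen route, and two C–O bonds form in one operation. The C6 methyl group blocks the second ortho position, so each benzoyl ring offers one site.
- **Against it here.** Aryl esters are weak donors, and the ortho methyl group twists the carbonyl out of the ring plane. The same carbonyls can also direct metalation into the phenoxy ring attached through oxygen (C3 and C5 of rings B and C). The medium is a strong acid with a trivalent iodine oxidant, so the benzyl ether and benzyl ester are liable to acidolysis, electron-rich ring C to oxidation, and the depside esters to acyl exchange with the anhydride. Both rings must react, or mono-hydroxylated mixtures result.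
- **Comparison.** Structurally the two plans reach equally simple precursors. Mechanistically the alternative rests on weak direction in an aggressive medium, whereas the chosen plan fixes its site beforehand with boron and runs near neutrality. In step count the alternative is shorter, at a clearly higher risk in its decisive step.

**Alternative 3:** The cut removes the C2–C3 and C1–C6 bonds of ring C, so the benzene ring is made from a pyranone and an alkyne.

- **Forward key step.** A6 (4-hydroxy-6-methyl-2H-pyran-2-one) would be O-acylated with acid 7 to give A7 (6-methyl-2-oxo-2H-pyran-4-yl 2-(benzyloxy)-4-{[2,4-bis(benzyloxy)-6-methylbenzoyl]oxy}-6-methylbenzoate). Heating A7 with A8 (benzyl 3-methoxyprop-2-ynoate) should give a [4+2] adduct across C3 and C6 of the pyranone. Decarboxylative cycloreversion of the bridged lactone would close ring C as the arene A9 (benzyl 4-[(2-(benzyloxy)-4-{[2,4-bis(benzyloxy)-6-methylbenzoyl]oxy}-6-methylbenzoyl)oxy]-2-methoxy-6-methylbenzoate).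
- **In its favour.** A6 is cheap, no boron or metal is needed for the ring-forming event, and ring C appears with all four substituents placed. The polarity of the partners is matched (nucleophilic C3 of the pyranone to the methoxy-bearing alkyne carbon). A9 is all-benzyl, so the end is one hydrogenolysis, equal to the chosen plan. The total step count is about equal.
- **Against it here.** 2-Pyranones are reluctant dienes that usually need temperatures well above 150 °C. A7 is a vinylogous mixed anhydride and thus an acyl donor, prone to O-to-C3 acyl migration and acyl transfer when heated. A8 is a push–pull alkyne of limited thermal stability that must be made. The five-step acid 7 is exposed to these forcing conditions late in the route, and the regiochemistry rests on an electronic preference, not on a fixed site.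
- **Comparison.** Structurally the alternative builds ring C where the chosen plan functionalises an existing ring. Mechanistically it asks a thermally labile enol ester to survive a hot cycloaddition, whereas the chosen plan forms one C–O bond at 60 °C at a position fixed in advance. In step economy the two are about equal, with the alternative one step longer in its longest line.

Key step: step 8

Remark: the target has no stereocentre, so no step has to control configuration. Compounds 1, 8 and 10 and the two benzylic bromides are taken as purchasable. Relative to a tert-butyl ester design, only the ester group on ring C is changed; the bond formed in step 8 and the skeletons of 7, 12 and 13 are unchanged.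

## Route

Step 1
Reactants: 1 2,4-dihydroxy-6-methylbenzaldehyde (orsellinaldehyde)
Product: 2 2,4-bis(benzyloxy)-6-methylbenzaldehyde
Conditions: BnBr, K2CO3, DMF, 60 °C
Reagents that add atoms: benzyl bromide, BrCc1ccccc1
Why: Williamson ether synthesis on both phenoxides; gentle warming should also alkylate the hydrogen-bonded 2-OH, and the aldehyde is inert to carbonate.

Step 2
Reactants: 2 2,4-bis(benzyloxy)-6-methylbenzaldehyde
Product: 3 2,4-bis(benzyloxy)-6-methylbenzoic acid
Conditions: NaClO2, NaH2PO4, 2-methyl-2-butene, t-BuOH/THF/H2O, rt
Reagents that add atoms: sodium chlorite, [Na+].[O-]Cl=O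
Why: Pinnick oxidation; chlorous acid adds to the aldehyde and fragments to the acid, while the alkene traps HOCl so the electron-rich ring is not chlorinated and the benzyl ethers are untouched.

Step 3
Reactants: 3 2,4-bis(benzyloxy)-6-methylbenzoic acid; 1 2,4-dihydroxy-6-methylbenzaldehyde
Product: 5 4-formyl-3-hydroxy-5-methylphenyl 2,4-bis(benzyloxy)-6-methylbenzoate, via mixed trifluoroacetic anhydride 4 (not isolated)
Conditions: (CF3CO)2O, toluene, 0 °C to rt; then 1
Reagents that add atoms: none
Why: Mixed-anhydride esterification, the standard way to make depside esters from 2,6-disubstituted benzoic acids, in which an acylium-like donor makes hindrance at the acyl carbon matter little. The 2-OH of 1 is held in a hydrogen bond to the formyl oxygen, so only the 4-OH should be acylated.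

Step 4
Reactants: 5 4-formyl-3-hydroxy-5-methylphenyl 2,4-bis(benzyloxy)-6-methylbenzoate
Product: 6 3-(benzyloxy)-4-formyl-5-methylphenyl 2,4-bis(benzyloxy)-6-methylbenzoate
Conditions: BnBr, K2CO3, acetone, reflux
Reagents that add atoms: benzyl bromide, BrCc1ccccc1
Why: Williamson ether synthesis on the remaining phenol under mild heterogeneous base; the aryl ester carbonyl is shielded by its two ortho substituents and should survive.

Step 5
Reactants: 6 3-(benzyloxy)-4-formyl-5-methylphenyl 2,4-bis(benzyloxy)-6-methylbenzoate
Product: 7 2-(benzyloxy)-4-{[2,4-bis(benzyloxy)-6-methylbenzoyl]oxy}-6-methylbenzoic acid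
Conditions: NaClO2, NaH2PO4, 2-methyl-2-butene, t-BuOH/THF/H2O, rt
Reagents that add atoms: sodium chlorite, [Na+].[O-]Cl=O
Why: Pinnick oxidation in a weakly acidic buffer reveals the carboxyl without any ester cleavage, so the depside ester and the benzyl ethers are not at risk.

Step 6
Reactants: 8 2-methoxy-6-methylbenzoic acid
Product: 9 3,5-dimethylbenzyl 2-methoxy-6-methylbenzoate
Conditions: 3,5-dimethylbenzyl bromide, K2CO3, DMF, rt
Reagents that add atoms: 3,5-dimethylbenzyl bromide, Cc1cc(C)cc(CBr)c1
Why: Carboxylate O-alkylation (SN2); the new bond is O–CH2, so the two ortho substituents that hinder the acyl carbon do not slow it.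

Step 7
Reactants: 9 3,5-dimethylbenzyl 2-methoxy-6-methylbenzoate; 10 bis(pinacolato)diboron (0.6 equiv)
Product: 12 (4-{[(3,5-dimethylbenzyl)oxy]carbonyl}-3-methoxy-5-methylphenyl)boronic acid, via pinacol boronate 11 (not isolated)
Conditions: [Ir(OMe)(cod)]2 (1.5 mol %), 4,4'-di-tert-butyl-2,2'-bipyridine (3 mol %), THF, 80 °C; then NaIO4, NH4OAc, THF/H2O, rt
Reagents that add atoms: water, O
Why: Iridium-catalysed aromatic C–H borylation is ruled by sterics: the tris(boryl)iridium species reacts only at a C–H with no ortho substituent, which is C4 of ring C alone, since every C–H of the 3,5-dimethylbenzyl ring lies between two substituents. Periodate then destroys the pinacol released on hydrolysis, a known one-pot borylation and unmasking, to leave the free boronic acid.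

Step 8
Reactants: 7 2-(benzyloxy)-4-{[2,4-bis(benzyloxy)-6-methylbenzoyl]oxy}-6-methylbenzoic acid; 12 (4-{[(3,5-dimethylbenzyl)oxy]carbonyl}-3-methoxy-5-methylphenyl)boronic acid (2 equiv)
Product: 13 3,5-dimethylbenzyl 4-[(2-(benzyloxy)-4-{[2,4-bis(benzyloxy)-6-methylbenzoyl]oxy}-6-methylbenzoyl)oxy]-2-methoxy-6-methylbenzoate
Conditions: Cu(OTf)2 (0.4 equiv), urea (1 equiv), 4 Å MS, EtOAc, dry air, 60 °C
Reagents that add atoms: none
Why: This is a Chan–Lam-type oxidative C–O coupling: the aryl group of 12 passes from boron to divalent copper, the carboxylate of 7 binds to the same metal, oxidation by a second divalent copper centre or by O2 gives an aryl(carboxylato) complex of trivalent copper, and C–O reductive elimination forms the C4–O bond of ring C, after which air returns monovalent copper to the divalent state. The closest known reaction is the Cu(OTf)2/urea coupling of arylboronic acids with aromatic and aliphatic carboxylic acids to give aryl esters. No ring is closed and no stereocentre is formed, so only site selectivity and chemoselectivity matter. The site is fixed by ipso substitution at the carbon that carries boron, which step 7 placed on C4. Chemoselectivity requires O-arylation to outrun protodeboronation, hydroxylation of the C–B bond and biaryl formation; a dry medium with molecular sieves, urea as a neutral oxygen ligand and an excess of the cheaper partner 12 serve this. Compound 7 has no free phenol, so diaryl ether formation cannot compete and its carboxylate is the only nucleophile offered to copper. The acid reacts through its remote oxygen, so the ortho benzyloxy and methyl groups that would hamper attack at the acyl carbon do not matter. The four benzylic protecting groups and the A–B aryl ester should tolerate the mildly acidic Cu(OTf)2 medium at 60 °C, which a tert-butyl ester might not.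

Step 9
Reactants: 13 3,5-dimethylbenzyl 4-[(2-(benzyloxy)-4-{[2,4-bis(benzyloxy)-6-methylbenzoyl]oxy}-6-methylbenzoyl)oxy]-2-methoxy-6-methylbenzoate
Product: 14 4-({4-[(2,4-dihydroxy-6-methylbenzoyl)oxy]-2-hydroxy-6-methylbenzoyl}oxy)-2-methoxy-6-methylbenzoic acid (CNP0283563.0)
Conditions: H2 (1 atm), 10% Pd/C, THF/EtOAc, rt
Reagents that add atoms: none
Why: Catalytic hydrogenolysis should cleave all four benzylic C–O bonds (three benzyl ethers and the 3,5-dimethylbenzyl ester) in one operation. Aryl esters and the methyl ether are inert, and the aprotic solvent avoids solvolysis of the depside esters.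

## Compound list

1 | 2,4-dihydroxy-6-methylbenzaldehyde (orsellinaldehyde) | Cc1cc(O)cc(O)c1C=O | starting material
2 | 2,4-bis(benzyloxy)-6-methylbenzaldehyde | Cc1cc(OCc2ccccc2)cc(OCc2ccccc2)c1C=O | intermediate
3 | 2,4-bis(benzyloxy)-6-methylbenzoic acid | Cc1cc(OCc2ccccc2)cc(OCc2ccccc2)c1C(=O)O | intermediate
4 | 2,4-bis(benzyloxy)-6-methylbenzoic trifluoroacetic anhydride | Cc1cc(OCc2ccccc2)cc(OCc2ccccc2)c1C(=O)OC(=O)C(F)(F)F | intermediate (not isolated)
5 | 4-formyl-3-hydroxy-5-methylphenyl 2,4-bis(benzyloxy)-6-methylbenzoate | Cc1cc(OC(=O)c2c(C)cc(OCc3ccccc3)cc2OCc2ccccc2)cc(O)c1C=O | intermediate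
6 | 3-(benzyloxy)-4-formyl-5-methylphenyl 2,4-bis(benzyloxy)-6-methylbenzoate | Cc1cc(OC(=O)c2c(C)cc(OCc3ccccc3)cc2OCc2ccccc2)cc(OCc2ccccc2)c1C=O | intermediate
7 | 2-(benzyloxy)-4-{[2,4-bis(benzyloxy)-6-methylbenzoyl]oxy}-6-methylbenzoic acid | Cc1cc(OC(=O)c2c(C)cc(OCc3ccccc3)cc2OCc2ccccc2)cc(OCc2ccccc2)c1C(=O)O | intermediate
8 | 2-methoxy-6-methylbenzoic acid | COc1cccc(C)c1C(=O)O | starting material
9 | 3,5-dimethylbenzyl 2-methoxy-6-methylbenzoate | COc1cccc(C)c1C(=O)OCc1cc(C)cc(C)c1 | intermediate
10 | bis(pinacolato)diboron | CC1(C)OB(OC1(C)C)B1OC(C)(C)C(C)(C)O1 | starting material
11 | 3,5-dimethylbenzyl 2-methoxy-6-methyl-4-(4,4,5,5-tetramethyl-1,3,2-dioxaborolan-2-yl)benzoate | COc1cc(B2OC(C)(C)C(C)(C)O2)cc(C)c1C(=O)OCc1cc(C)cc(C)c1 | intermediate (not isolated)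
12 | (4-{[(3,5-dimethylbenzyl)oxy]carbonyl}-3-methoxy-5-methylphenyl)boronic acid | COc1cc(B(O)O)cc(C)c1C(=O)OCc1cc(C)cc(C)c1 | intermediate
13 | 3,5-dimethylbenzyl 4-[(2-(benzyloxy)-4-{[2,4-bis(benzyloxy)-6-methylbenzoyl]oxy}-6-methylbenzoyl)oxy]-2-methoxy-6-methylbenzoate | COc1cc(OC(=O)c2c(C)cc(OC(=O)c3c(C)cc(OCc4ccccc4)cc3OCc3ccccc3)cc2OCc2ccccc2)cc(C)c1C(=O)OCc1cc(C)cc(C)c1 | intermediate
14 | 4-({4-[(2,4-dihydroxy-6-methylbenzoyl)oxy]-2-hydroxy-6-methylbenzoyl}oxy)-2-methoxy-6-methylbenzoic acid | COc1cc(OC(=O)c2c(C)cc(OC(=O)c3c(C)cc(O)cc3O)cc2O)cc(C)c1C(=O)O | target

## Step count and risk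

Total step count: 9. Longest linear sequence: 7 steps (steps 1, 2, 3, 4, 5, 8, 9) from 1; the ring C branch (steps 6 and 7) joins at step 8.

**Step 8 (key step).** The most likely failure is protodeboronation and oxidative hydroxylation of 12 running ahead of carboxylate transfer, because the twisted, hindered carboxylate of 7 may bind copper slowly. A lesser risk is Lewis-acid loss of the ortho benzyl ether of 7 followed by arylation of the freed phenol. The fallback replaces aryl transfer by acyl transfer; it sets out from 12 and 7 and returns at 13. Boronic acid 12 is oxidised with aqueous H2O2 in THF to 3,5-dimethylbenzyl 4-hydroxy-2-methoxy-6-methylbenzoate F1, so the sterically placed boron still decides which carbon bears oxygen. Acid 7 is activated with (CF3CO)2O in toluene as 2-(benzyloxy)-4-{[2,4-bis(benzyloxy)-6-methylbenzoyl]oxy}-6-methylbenzoic trifluoroacetic anhydride F2, which acylates F1 to give 13.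

**Step 7.** The most likely failure is incomplete unmasking of the pinacol ester in the crude borylation mixture, where iridium residues and boron by-products consume periodate, together with some oxidation of the C–B bond; borylation at a wrong site is not expected. The fallback sets out from 9 and returns at 12. The borylation is stopped at 11, which is isolated. KHF2 in aqueous methanol converts 11 into potassium (4-{[(3,5-dimethylbenzyl)oxy]carbonyl}-3-methoxy-5-methylphenyl)trifluoroborate F3, a crystalline salt that is washed free of pinacol. Me3SiCl and water in MeCN then hydrolyse F3 to 12.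

**Step 3.** The most likely failure is poor discrimination between the two hydroxyls of 1 in the acidic medium (a second acylation, or trifluoroacetylation of the 4-OH that stalls the reaction), with ring C-acylation by the acylium-like donor as a further possibility. The fallback is base-mediated, with selectivity drawn from acidity instead of hydrogen bonding; it sets out from 3 and returns at 5. (COCl)2 with catalytic DMF converts 3 into 2,4-bis(benzyloxy)-6-methylbenzoyl chloride F4. F4 is added to 1 with one equivalent of Et3N and catalytic DMAP in CH2Cl2 at 0 °C, where only the more acidic 4-OH (para to the formyl group) is deprotonated, giving 5.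

**Step 4.** The most likely failure is cleavage of the A–B aryl ester by carbonate or by the phenoxide of 5, since the leaving phenoxide is stabilised by the para formyl group, or slow alkylation of the hydrogen-bonded phenol. The fallback installs the benzyl ether before the depside bond; it sets out from 1 and returns at 6, at the cost of two extra steps. Allyl bromide with one equivalent of K2CO3 in acetone alkylates the more acidic 4-OH of 1 to give 4-(allyloxy)-2-hydroxy-6-methylbenzaldehyde F5. BnBr and K2CO3 in DMF give 4-(allyloxy)-2-(benzyloxy)-6-methylbenzaldehyde F6. Pd(PPh3)4, a zerovalent palladium catalyst, with morpholine removes the allyl group to give 2-(benzyloxy)-4-hydroxy-6-methylbenzaldehyde F7. F7 is acylated with the mixed anhydride 4, made from 3 as in step 3, to give 6.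

## Further compounds

F1 | step 8 | 3,5-dimethylbenzyl 4-hydroxy-2-methoxy-6-methylbenzoate | COc1cc(O)cc(C)c1C(=O)OCc1cc(C)cc(C)c1
F2 | step 8 | 2-(benzyloxy)-4-{[2,4-bis(benzyloxy)-6-methylbenzoyl]oxy}-6-methylbenzoic trifluoroacetic anhydride | Cc1cc(OC(=O)c2c(C)cc(OCc3ccccc3)cc2OCc2ccccc2)cc(OCc2ccccc2)c1C(=O)OC(=O)C(F)(F)F
F3 | step 7 | potassium (4-{[(3,5-dimethylbenzyl)oxy]carbonyl}-3-methoxy-5-methylphenyl)trifluoroborate | [K+].COc1cc([B-](F)(F)F)cc(C)c1C(=O)OCc1cc(C)cc(C)c1
F4 | step 3 | 2,4-bis(benzyloxy)-6-methylbenzoyl chloride | Cc1cc(OCc2ccccc2)cc(OCc2ccccc2)c1C(Cl)=O
F5 | step 4 | 4-(allyloxy)-2-hydroxy-6-methylbenzaldehyde | C=CCOc1cc(C)c(C=O)c(O)c1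
F6 | step 4 | 4-(allyloxy)-2-(benzyloxy)-6-methylbenzaldehyde | C=CCOc1cc(C)c(C=O)c(OCc2ccccc2)c1
F7 | step 4 | 2-(benzyloxy)-4-hydroxy-6-methylbenzaldehyde | Cc1cc(O)cc(OCc2ccccc2)c1C=O
A1 | alternative 1 | benzyl 4-[(2-diazo-4-methyl-3-oxopent-4-enoyl)oxy]-2-methoxy-6-methylbenzoate | COc1cc(OC(=O)C(=[N+]=[N-])C(=O)C(C)=C)cc(C)c1C(=O)OCc1ccccc1
A2 | alternative 1 | (ethynyloxy)triisopropylsilane | C#CO[Si](C(C)C)(C(C)C)C(C)C
A3 | alternative 1 | benzyl 4-({4-hydroxy-6-methyl-2-[(triisopropylsilyl)oxy]benzoyl}oxy)-2-methoxy-6-methylbenzoate | COc1cc(OC(=O)c2c(C)cc(O)cc2O[Si](C(C)C)(C(C)C)C(C)C)cc(C)c1C(=O)OCc1ccccc1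
A4 | alternative 2 | benzyl 4-[(4-{[4-(benzyloxy)-2-methylbenzoyl]oxy}-2-methylbenzoyl)oxy]-2-methoxy-6-methylbenzoate | COc1cc(OC(=O)c2ccc(OC(=O)c3ccc(OCc4ccccc4)cc3C)cc2C)cc(C)c1C(=O)OCc1ccccc1
A5 | alternative 2 | benzyl 4-[(4-{[4-(benzyloxy)-2-hydroxy-6-methylbenzoyl]oxy}-2-hydroxy-6-methylbenzoyl)oxy]-2-methoxy-6-methylbenzoate | COc1cc(OC(=O)c2c(O)cc(OC(=O)c3c(O)cc(OCc4ccccc4)cc3C)cc2C)cc(C)c1C(=O)OCc1ccccc1
A6 | alternative 3 | 4-hydroxy-6-methyl-2H-pyran-2-one | Cc1cc(O)cc(=O)o1
A7 | alternative 3 | 6-methyl-2-oxo-2H-pyran-4-yl 2-(benzyloxy)-4-{[2,4-bis(benzyloxy)-6-methylbenzoyl]oxy}-6-methylbenzoate | Cc1cc(OC(=O)c2c(C)cc(OC(=O)c3c(C)cc(OCc4ccccc4)cc3OCc3ccccc3)cc2OCc2ccccc2)cc(=O)o1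
A8 | alternative 3 | benzyl 3-methoxyprop-2-ynoate | COC#CC(=O)OCc1ccccc1
A9 | alternative 3 | benzyl 4-[(2-(benzyloxy)-4-{[2,4-bis(benzyloxy)-6-methylbenzoyl]oxy}-6-methylbenzoyl)oxy]-2-methoxy-6-methylbenzoate | COc1cc(OC(=O)c2c(C)cc(OC(=O)c3c(C)cc(OCc4ccccc4)cc3OCc3ccccc3)cc2OCc2ccccc2)cc(C)c1C(=O)OCc1ccccc1
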